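The numbers in the tables are simulated with made-up constants; scatter was added.

One thing holds in every flask of this series: each product is made from partner and its own substrate, so partner stands in both making rates and cancels from their ratio. At any moment, left-handed rate over right-handed rate is therefore a constant, the selectivity factor, times left-handed substrate over right-handed substrate. The question is how far that substrate ratio drifts from one.

| setting | Thursday's | Sunday's | Saturday's | noon | winter | dawn | summer |
|---|---|---|---|---|---|---|---|
| left-handed substrate | 0.25 M | 0.25 M | 0.25 M | 0.25 M | 0.25 M | 0.25 M | 0.25 M |
| right-handed substrate | 0.25 M | 0.25 M | 0.25 M | 0.25 M | 0.25 M | 0.25 M | 0.25 M |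
| partner | 0.15 M | 0.43 M | 0.66 M | 0.200 M | 0.300 M | 0.500 M | 0.800 M |
| remark | run made earlier | run made earlier | run made earlier |  |  |  |  |
| time |  |  |  | 5.0 min | 5.0 min | 5.0 min | 5.0 min |

| run | time / min | left-handed product / % | right-handed product / % |
|---|---|---|---|
| Thursday's | 0.417 | 8.1 | 3.9 |
| Thursday's | 1.33 | 15.6 | 7.1 |
| Thursday's | 2.50 | 18.4 | 8.4 |
| Thursday's | 4.00 | 20.5 | 8.4 |
| Thursday's | 5.00 | 20.7 | 8.6 |
| Sunday's | 1.00 | 33.6 | 15.1 |
| Sunday's | 2.00 | 43.2 | 19.5 |
| Sunday's | 3.00 | 48.2 | 21.8 |
| Sunday's | 4.00 | 50.7 | 22.8 |
| Sunday's | 5.00 | 52.9 | 23.6 |
| Saturday's | 0.417 | 28.7 | 14.0 |
| Saturday's | 1.33 | 50.4 | 23.1 |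
| Saturday's | 2.50 | 57.6 | 27.2 |
| Saturday's | 4.00 | 62.2 | 29.1 |
| Saturday's | 5.00 | 63.5 | 30.3 |

(each reading ± 0.3 percentage points)

- partner is single-handed; left-handed substrate and right-handed substrate are mirror images of each other, charged as a racemate, each of them at the stated concentration
- reactions considered so far: achiral form -> decomposed reagent; left-handed substrate <-> achiral form; partner + left-handed substrate -> left-handed product; right-handed substrate <-> achiral form; partner + right-handed substrate -> right-handed product
- an excess is the difference of the two amounts in percent of their sum
- "hardly changes" means that all values lie within two and a half points (for a concentration: within two and a half percent of the largest)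
- the handed part of partner does not stay in what it makes, so the products of the two hands are mirror images too

- excess of left-handed product over right-handed product at the end for noon, winter, dawn, summer, in this order
- the shape of the row from first to last (hardly changes / rises, then falls / rises all the way / falls, then rises / falls all the way)

Ada and Ben agree on one point: Saturday's left-handed product reads 63.5%, above the 50.0% charged as that hand, so substrate does pass through the achiral form.

Ada holds that this passage keeps the two substrates equal, so that each flask makes the same excess. A single reading such as 8.6% is rough with a scatter of 0.3 percentage points, so she sums the columns of Thursday's flask, which has less partner than the other two. The ratio of the left-handed sum to the right-handed sum is her selectivity factor, 2.29. As an excess that is 39.2%, and her row stays flat there.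

Ben sums the other two flasks the same way. He gets 2.22 on Sunday and 2.12 on Saturday, lower with more partner and both below 2.29. Held against her 2.29, a reading with its scatter, his sums read by the rule as substrate ratios near 0.969 and 0.926, averaged over each run: in these readings the left-handed substrate lags.

As excesses his ratios are 38.0% and 35.9%. Joining the three excesses by straight lines and running the last line on to 0.800 M, I reckon 39.0% for noon and 34.7% for summer, so I side with Ben.

The forecast takes Ben's side with other numbers, 40.5%, 39.3%, 37% and 34%, falls all the way, on the ground that “left-handed substrate is depleted faster than it is replenished”.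

The flask gives 38.8%, 38.4%, 37.4% and 35.6%: the row falls all the way, by 3.2 points in total.

    achiral form → decomposed reagent (k = 0.0296 s⁻¹)
    left-handed substrate ⇌ achiral form (K = 0.0510, k = 0.171 s⁻¹)
    partner + left-handed substrate → left-handed product (k = 0.0593 M⁻¹ s⁻¹)
    right-handed substrate ⇌ achiral form (K = 0.0510, k = 0.171 s⁻¹)
    partner + right-handed substrate → right-handed product (k = 0.0257 M⁻¹ s⁻¹)

Ada keeps the stretch from noon to dawn, where the fall is 1.4 points, inside the margin for "hardly changes". At the end of summer, 0.65% of the left-handed substrate stood against 0.69% of the right-handed, each of its own charge. Multiplied by 2.29, that ratio gives a rate ratio of 2.15, an excess of 36.5% in what summer was making at the end. The same reckoning for noon, from 46% and 46%, gives 39.2%.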